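The earlier runs and the new flask come from a simulation with made-up constants; noise was put on by code.

The flask was to be read at 8.0 h, so I turned the cedar run into times to hold against that hour.

- cedar: solid substrate 0.0050 M; run made earlier
- flask: solid substrate 0.010 M; time 8.0 h

cedar run (percent of the solid substrate charged)

| time / h | product / % | solid substrate / % |
|---|---|---|
| 0.333 | 18.9 | 33.7 |
| 0.667 | 45.4 | 0 |
| 1.00 | 57.1 | 0.2 |
| 1.33 | 61.0 | 0 |
| 1.50 | 61.5 | 0 |
| 2.00 | 62.1 | 0 |
| 2.50 | 61.6 | 0.1 |

(readings scatter by 0.3 percentage points)

- as a solid, counted per litre of solution: solid substrate
- the numbers in the tables scatter by 0.3 percentage points (one standard deviation)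
- at the start none of the solid substrate is in solution

- amber: doubling the dissolution coefficient of the solid substrate, all else as stated
- grey: doubling the solubility of the solid substrate, all else as stated

* product at 8.0 h, in percent of the solid substrate charged
* the change that raises the amount of product at 8.0 h, in percent of the solid substrate charged most ("none" if none brings more than 2 percentage points) (amber / grey / none)
* amount of product at 8.0 h, in percent of the solid substrate charged, after amber

I took the dissolution by itself first. In the cedar run the solid substrate had fallen to 33.7% by 0.333 h, which read as a dissolving speed r of 0.00995 M h⁻¹. For the flask this gave 1.00 h as the clearing time t_c, the charge divided by that speed. That step gave me a time but no yield.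

Adding the conversion gave a yield, read as the level of the cedar product, 62.1% at 2.00 h and 61.6% at 2.50 h. I then added the lag behind dissolution. The gap to that level fell from 17 percentage points at 0.667 h to 5 points at 1.00 h, a half-life of 0.191 h. Between t_c and the reading lay 36.6 such half-lives, so I expected the flask to have reached the level by then.

Last came amber and grey, which I expected to act on t_c. Since t_c was shorter than the reading time, I reckoned that neither would raise the flask's yield, and I kept 62.1% for the flask with and without amber. My doubt was that r had been read on a charge half that of the flask.

The forecast gave 62% (range 56% to 63%), none as the best change, and 62% after amber (range 54% to 63%), on the ground that “Faster dissolution or higher solubility changes only the timing”.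

The flask gave 62.0%, none as the best change, and 62.0% after amber.

solid substrate ⇌ starting material, rate k1*(cs1 - [starting material]) while solid is left; crystals form when [starting material] > cs1 (solubility = 6.20 mM, k = 5.79 × 10⁻⁴ s⁻¹); starting material ⇌ product (K = 1.63, k = 6.30 × 10⁻⁴ s⁻¹) In the flask solid substrate dissolved while starting material passed into product, with 36.0% solid at 0.800 h where t_c had implied 20.4%. By 4.00 h the flask held 0% solid, 38.0% starting material and 62.0% product, an equilibrium (thermodynamic control) that stood to 8.00 h. Above the flask's charge, its product at the reading time first moved by 5 points at a charge of 0.0175 M. The neighbour charged with 0.025 M had a t_c of 2.51 h, yet at 8.00 h it held 35.5% solid and gave 39.9% product, its starting material at 6.15 mM against a solubility of 6.2 mM.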